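**Strategy.** The target is cut at its inter-unit C4–CH2 bond into two molecules of one α-methylene ketone (8, locants of tricyclo[4.3.2.0^{1,5}]undecane), joined at the end by a Michael addition. Compound 8 is cut at the C1–C9 bond of its six-membered ring C (C1, C5, C6, C7, C8, C9). The disconnection exploits that C1 is β and the C2 methylene α to the C3 ketone while C9 bears a methyl group: 8 is the formal intramolecular ene adduct of a 2-methylcyclopentenone (rings A and B) with a tethered but-3-enyl chain. A cobalt-hydride hydrogen-atom-transfer cycloisomerisation closes ring C, sets quaternary C1 and C9, and unveils the exocyclic enone in one isomerisation.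

Key step: step 4

Remarks on the chemistry:
- Ring A = C1–C5 (cyclopentanone), ring B = C1, C5, C6, C11, C10, ring C = C1, C5, C6, C7, C8, C9. Primed locants refer to the saturated-ketone half of 11.
- Both halves of 11 come from the same batch of 8, so no ring is formed after step 4.
- CIP descriptors were derived from the SMILES; where a name and a SMILES differ, the SMILES holds.
- The ligand antipode in step 1 is the one that delivers the 3S adduct; the sense is to be confirmed on the first adduct.

Step 1
Reactants: 1 4,4-dimethylcyclopent-2-en-1-one; 2 but-3-en-1-ylmagnesium bromide; 3 1-bromobut-2-yne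
Product: 5 (2S,3S)-2-(but-2-yn-1-yl)-3-(but-3-en-1-yl)-4,4-dimethylcyclopentan-1-one, via magnesium enolate 4 (not isolated)
Conditions: 2 (Et2O, 1.2 equiv), CuBr·SMe2 (5 mol %), (R)-1-[(S)-2-(diphenylphosphino)ferrocenyl]ethyldicyclohexylphosphine (Josiphos type, 6 mol %), t-BuOMe, −78 °C; then 3 (1.5 equiv), DMPU, −78 °C → rt
Reagents that add atoms: none
Why: Copper-catalysed asymmetric conjugate addition of the Grignard reagent followed by alkylation of the magnesium enolate (tandem conjugate addition–enolate trapping): the chiral copper–diphosphine complex selects the enone face and so sets C3, and the propargylic bromide then enters C2 anti to the new butenyl group, which gives the trans-2,3 arrangement.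

Step 2
Reactants: 5 (2S,3S)-2-(but-2-yn-1-yl)-3-(but-3-en-1-yl)-4,4-dimethylcyclopentan-1-one
Product: 6 (2S,3S)-3-(but-3-en-1-yl)-4,4-dimethyl-2-(2-oxobutyl)cyclopentan-1-one
Conditions: Ph3PAuNTf2 (2 mol %), H2O (5 equiv), 1,4-dioxane, 50 °C
Reagents that add atoms: water, O
Why: Gold-catalysed alkyne hydration with anchimeric assistance by the ring ketone, whose oxygen attacks the proximal alkyne carbon 5-exo-dig so that the new carbonyl lies 1,4 to the ring ketone, while the terminal alkene is not activated by monovalent gold under these conditions.

Step 3
Reactants: 6 (2S,3S)-3-(but-3-en-1-yl)-4,4-dimethyl-2-(2-oxobutyl)cyclopentan-1-one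
Product: 7 (6S,6aS)-6-(but-3-en-1-yl)-3,5,5-trimethyl-4,5,6,6a-tetrahydropentalen-2(1H)-one
Conditions: KOH (1 M), EtOH, 70 °C
Reagents that add atoms: none
Why: Intramolecular aldol condensation of the 1,4-diketone (the CH2 of the ethyl ketone adds to the ring carbonyl, then E1cB loss of water) closes ring A as the conjugated tetrasubstituted cyclopentenone, and C6a, which can equilibrate through the dienolate, settles with the butenyl group trans to C1 on the convex face.

Step 4
Reactants: 7 (6S,6aS)-6-(but-3-en-1-yl)-3,5,5-trimethyl-4,5,6,6a-tetrahydropentalen-2(1H)-one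
Product: 8 (1S,5S,6S,9S)-9,11,11-trimethyl-2-methylidenetricyclo[4.3.2.0^{1,5}]undecan-3-one
Conditions: Co(salen)Cl [salen = N,N′-bis(3,5-di-tert-butylsalicylidene)-1,2-cyclohexanediaminate] (5 mol %), PhSiH3 (10 mol %), benzene (0.02 M), rt, Ar
Reagents that add atoms: none
Why: Proposed new method: a trivalent cobalt hydride formed from Co(salen)Cl and PhSiH3 transfers a hydrogen atom to the terminal CH2 of the butenyl group (Markovnikov), the secondary radical at the future C9 adds to the enone β-carbon (C3a of 7, the future C1), and the tertiary α-keto radical at the future C2 returns a hydrogen atom from its methyl group to divalent cobalt, which regenerates the hydride and unveils the exocyclic enone in a redox-neutral formal intramolecular ene reaction. The closest known reaction types are the Co(salen)-catalysed hydrogen-atom-transfer cycloisomerisation of dienes and, for the last event, catalytic chain transfer in methacrylate polymerisation, where divalent cobalt abstracts hydrogen from the α-methyl group of a tertiary α-carbonyl radical. Ring C is closed in the 6-exo-trig mode and no other ring is formed. C1 is set by the tether, which reaches only the face of ring B that carries the butenyl chain, so the new bond is cis to C7 and rings A and B stay cis-fused; C9 is set in a chair-like transition state with its methyl group pseudo-axial (anti to C10), because the pseudo-equatorial position would clash with the C2 methyl group held in the enone plane (allylic 1,3-strain). The step needs hydrogen-atom transfer to the monosubstituted alkene and not to the tetrasubstituted enone, ring closure faster than hydrogen return from C8 (alkene migration), and hydrogen return from the C2 methyl group only: the first rests on the accessibility of the terminal alkene, the second on the polarity match of a nucleophilic radical with an enone held within reach, the third on the absence of any other hydrogen β to the C2 radical, C1 being quaternary.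

Step 5
Reactants: 8 (1S,5S,6S,9S)-9,11,11-trimethyl-2-methylidenetricyclo[4.3.2.0^{1,5}]undecan-3-one (two molecules)
Product: 11 target, via lithium dienolate 9 (not isolated), via lithium enolate 10 (not isolated)
Conditions: LiHMDS (0.55 equiv), THF, −78 → −40 °C; then AcOH, −78 °C
Reagents that add atoms: none
Why: Michael addition: C4 is the only enolisable position of 8, its cross-conjugated lithium dienolate adds to the exocyclic methylene carbon of a second molecule of 8 with the new bond at C4 formed anti to the C5–C6 bond, a second ring-forming Michael addition is excluded because it would need a bridgehead enolate, and protonation at C2′ from the face opposite the axial C9′ methyl group should place the CH2 link cis to C9′ as in the target.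

**Compound list**

1 | 4,4-dimethylcyclopent-2-en-1-one | CC1(C)CC(=O)C=C1 | starting material
2 | but-3-en-1-ylmagnesium bromide | C=CCC[Mg]Br | starting material
3 | 1-bromobut-2-yne | CC#CCBr | starting material
4 | bromomagnesium (3S)-3-(but-3-en-1-yl)-4,4-dimethylcyclopent-1-en-1-olate | C=CCC[C@H]1C=C(O[Mg]Br)CC1(C)C | intermediate
5 | (2S,3S)-2-(but-2-yn-1-yl)-3-(but-3-en-1-yl)-4,4-dimethylcyclopentan-1-one (trans) | O=C1CC(C)(C)[C@@H](CCC=C)[C@@H]1CC#CC | intermediate
6 | (2S,3S)-3-(but-3-en-1-yl)-4,4-dimethyl-2-(2-oxobutyl)cyclopentan-1-one | O=C1CC(C)(C)[C@@H](CCC=C)[C@@H]1CC(=O)CC | intermediate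
7 | (6S,6aS)-6-(but-3-en-1-yl)-3,5,5-trimethyl-4,5,6,6a-tetrahydropentalen-2(1H)-one (butenyl trans to C1) | CC1=C2CC(C)(C)[C@@H](CCC=C)[C@@H]2CC1=O | intermediate
8 | (1S,5S,6S,9S)-9,11,11-trimethyl-2-methylidenetricyclo[4.3.2.0^{1,5}]undecan-3-one (monomeric enone, C9 methyl axial on ring C) | C=C1C(=O)C[C@H]2[C@@H]3CC[C@H](C)[C@]12CC3(C)C | intermediate
9 | lithium C3,C4-dienolate of 8 (stereocentres as in 8) | C=C1C(O[Li])=C[C@H]2[C@@H]3CC[C@H](C)[C@]12CC3(C)C | intermediate
10 | lithium C2′,C3′-enolate of 11 (Michael adduct before protonation) | C=C1C(=O)[C@H](CC2=C(O[Li])C[C@H]3[C@@H]4CC[C@H](C)[C@]23CC4(C)C)[C@H]2[C@@H]3CC[C@H](C)[C@]12CC3(C)C | intermediate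
11 | (1S,4R,5R,6S,9S)-9,11,11-trimethyl-2-methylidene-4-{[(1S,2S,5S,6S,9S)-9,11,11-trimethyl-3-oxotricyclo[4.3.2.0^{1,5}]undecan-2-yl]methyl}tricyclo[4.3.2.0^{1,5}]undecan-3-one | C=C1C(=O)[C@H](C[C@@H]2C(=O)C[C@H]3[C@@H]4CC[C@H](C)[C@]23CC4(C)C)[C@H]2[C@@H]3CC[C@H](C)[C@]12CC3(C)C | target

Total step count: 5
Longest linear sequence: 5 (compound 8 enters step 5 twice)

**Steps most likely to fail**

Step 4 (labelled step). The secondary radical may return its hydrogen from C8 to divalent cobalt before it closes the ring, which moves the alkene inward and opens a 5-exo pathway. Addition to the fully substituted enone carbon may also be slow, and the preference for the axial C9 methyl group may be incomplete. The fallback uses known chemistry and sets out from 7. Reductive hydrogen-atom-transfer olefin–enone coupling (Fe(acac)3, PhSiH3, EtOH/ethylene glycol, 60 °C) forms the same C1–C9 bond and should give the saturated 2-methyl ketone F1, in which both C2 epimers serve. Bromination through the more substituted enol (PhNMe3Br3, THF, rt) should give the tertiary α-bromo ketone F2. Dehydrobromination (Li2CO3, LiBr, DMF, 120 °C) can only run toward the methyl group, because C1 bears no hydrogen, and returns to 8.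

Step 1. Facial discrimination by the chiral copper catalyst may be insufficient at the β-carbon next to the gem-dimethyl group. Proton exchange between product ketone and magnesium enolate may also lead to regioisomeric or double alkylation. The fallback sets out from 1 and 2 and separates the two events without asymmetric catalysis. Conjugate addition with CuI (10 mol %) and Me3SiCl in THF at −78 °C gives the racemic trimethylsilyl enol ether F3, which is isolated. MeLi (THF, 0 °C) releases the lithium enolate regiospecifically, and alkylation with 3 in THF/DMPU gives the racemic trans ketone F4. Preparative chromatography on a chiral stationary phase resolves F4, and the (2S,3S) enantiomer is 5.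

Step 5. The adduct enolate may add to further enone (oligomerisation), and face selectivity may be poor in the protonation at C2′ or in the bond formation at C4. The fallback sets out from 8 and replaces the basic one-pot process by a Mukaiyama–Michael addition with a separate protonation. Me3SiOTf and Et3N in CH2Cl2 at 0 °C convert 8 into the silyl dienol ether F5. F5 and a second equivalent of 8 combine under Me3SiNTf2 (5 mol %) in CH2Cl2 at −78 °C, with silyl transfer, to the silyl enol ether F6, which is isolated. Protonation under kinetic control with HF·pyridine in THF at −78 °C gives 11.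

**Further compounds**

F1 | step 4 | (1S,2S,5S,6S,9S)-2,9,11,11-tetramethyltricyclo[4.3.2.0^{1,5}]undecan-3-one (drawn as the epimer with the C2 methyl cis to C9) | C[C@@H]1C(=O)C[C@H]2[C@@H]3CC[C@H](C)[C@]12CC3(C)C
F2 | step 4 | 2-bromo-2,9,11,11-tetramethyltricyclo[4.3.2.0^{1,5}]undecan-3-one (bromine on the face opposite C9) | C[C@]1(Br)C(=O)C[C@H]2[C@@H]3CC[C@H](C)[C@]12CC3(C)C
F3 | step 1 | racemic {[3-(but-3-en-1-yl)-4,4-dimethylcyclopent-1-en-1-yl]oxy}trimethylsilane | C=CCCC1C=C(O[Si](C)(C)C)CC1(C)C
F4 | step 1 | racemic trans-2-(but-2-yn-1-yl)-3-(but-3-en-1-yl)-4,4-dimethylcyclopentan-1-one | O=C1CC(C)(C)[C@@H](CCC=C)[C@@H]1CC#CC.O=C1CC(C)(C)[C@H](CCC=C)[C@H]1CC#CC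
F5 | step 5 | trimethylsilyl C3,C4-dienol ether of 8 | C=C1C(O[Si](C)(C)C)=C[C@H]2[C@@H]3CC[C@H](C)[C@]12CC3(C)C
F6 | step 5 | trimethylsilyl C2′,C3′-enol ether of 11 | C=C1C(=O)[C@H](CC2=C(O[Si](C)(C)C)C[C@H]3[C@@H]4CC[C@H](C)[C@]23CC4(C)C)[C@H]2[C@@H]3CC[C@H](C)[C@]12CC3(C)C
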